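Pre-initiator lasts far longer than initiator in this flask: its half-life by its own step is 4.9 d, against 0.15 d for initiator by its step with free monomer as charged.

free monomer 0.020 M; pre-initiator 1.0 mM; time 10 d

    free monomer + initiator → living end + monomer in chains (k1 = 9.4 M⁻¹ h⁻¹)
    free monomer + living end → monomer in chains + living end, rate k2*[living end]*[free monomer] (k2 = 13 M⁻¹ h⁻¹)
    2 living end → dead end (k3 = 55 M⁻¹ h⁻¹)
    pre-initiator → initiator (k4 = 0.0059 h⁻¹)

- average number of monomer units in a chain (chains begun, living or dead) at 10 d
- part of the free monomer that has reacted at 10 d

- two of one species on the left: rate k times its square, two consumed each time
- the average divides the monomer in chains by the number of chains begun, living and dead together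
- run time (flask): 10 d

Because of that gap, initiator passes on what pre-initiator releases, and my reckoning puts the chains begun by 10 d at 0.757 mM. With initiation alone, each chain takes one free monomer, so 3.79% reacts. This term is kept as a correction.

Growth is the other term. Free monomer falls pseudo-first-order, with 13 M⁻¹ h⁻¹ times c(living end) as its constant, so its loss is counted as exposure. In my reckoning with no living end dying, the exposure from growth comes to 1.45, and 76.5% reacts.

Termination then cuts this. Taking the supply of living ends as balanced by their loss in pairs gives a balance value of c(living end) = 2.32 × 10⁻⁴ M for the full charge of pre-initiator, and this value falls with the root of c(pre-initiator). The reckoned exposure from growth drops to 0.518, which is still more than the correction.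

Adding the correction, the exposure of the flask, the natural logarithm of charged over remaining free monomer, is reckoned at 0.556. That gives 42.6% reacted and 11.3 units per chain.

The forecast says 38.5% and 10.4, on the ground that “The living ends sit near the balance of slow initiation and termination”. My reckoning stands above it on both.

The flask gives 39.6% reacted and 10.7 units per chain. At 10.0 d, its living end is made at 0.815 of the rate at which it is used up. Read from the 60% of free monomer left, the exposure of this flask is 0.505, below the reckoned 0.556. In the reckoning, growth scales with the root of the pre-initiator charge and the correction with the charge itself. The neighbour flask with 0.0025 M of pre-initiator is thus reckoned at an exposure of 0.913, or 59.9% reacted. That neighbour flask gives 59.0%.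

The rate constants come from no measurement; the run is a simulation.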